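**Retrosynthetic overview**

- The target is oritin-(4α→8)-catechin. The last skeletal bond, C4 of the upper unit to C8 of the catechin unit, is made by Friedel–Crafts capture of a C4 benzylic cation by tetra-O-benzyl-(+)-catechin (C4 relayed from C3); global hydrogenolysis follows.
- Ring C of the upper unit is made in one flask from two simple arenes: an enol silane (ring A with C8a–F, C4, C3–OBn) and 3,4-bis(benzyloxy)benzaldehyde (ring B, C2, O1). An aldol forms C2–C3, then an SNAr forms O1–C8a.
- Enabling feature: C4 of the upper unit is held as a ketone. It is alpha to C3 (C3 becomes an enolate carbon) and ortho, through C4a, to C8a of ring A (C8a–F becomes SNAr-active). The same carbon later becomes the cation that accepts the catechin unit.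
- Stereocontrol: C2 by a chiral ammonium fluoride catalyst, C3 from C2 under thermodynamic control, C4 from C3 by anti attack; the lower unit is bought as (+)-catechin.
- Ring order: rings A and B and the whole lower unit are bought; upper ring C is the only ring formed (step 6).

Key step: step 6

Remark: the SMILES is read as upper unit (2R,3S,4S), 2,3-trans-3,4-trans, and lower unit (2R,3S)-catechin linked through C8.

Assumption: the cinchonidinium catalyst is taken to deliver the enolate to the Si face of the aryl aldehyde (2R series); if a trial shows the opposite sense, the pseudoenantiomeric cinchoninium salt is used with nothing else changed.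

**Route**

Step 1
Reactants: 1 2-fluoro-3,4-dimethoxybenzaldehyde
Product: 2 2-fluoro-3,4-dihydroxybenzaldehyde
Conditions: BBr3, CH2Cl2, −78 °C to rt; then H2O
Reagents that add atoms: none
Why: Lewis-acid aryl methyl ether cleavage; BBr3 complexes each ether oxygen and bromide removes the methyl group by SN2, while the aldehyde and the aryl fluoride are inert at this temperature.

Step 2
Reactants: 2 2-fluoro-3,4-dihydroxybenzaldehyde
Product: 3 3,4-bis(benzyloxy)-2-fluorobenzaldehyde
Conditions: BnBr, K2CO3, DMF, rt
Reagents that add atoms: benzyl bromide, BrCc1ccccc1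
Why: Williamson ether synthesis; both phenoxides are benzylated at room temperature, where the aldehyde-activated fluoride is not yet displaced by phenoxide.

Step 3
Reactants: 3 3,4-bis(benzyloxy)-2-fluorobenzaldehyde
Product: 4 2-(benzyloxy)-1-[3,4-bis(benzyloxy)-2-fluorophenyl]ethanol (racemic)
Conditions: Bu3SnCH2OBn, n-BuLi, THF, −78 °C; then 3; then H2O
Reagents that add atoms: tributyl[(benzyloxy)methyl]stannane, CCCC[Sn](CCCC)(CCCC)COCc1ccccc1
Why: tin–lithium exchange gives (benzyloxy)methyllithium, which adds 1,2 to the aldehyde at −78 °C (organolithium carbonyl addition); the racemic carbinol center is removed in step 4.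

Step 4
Reactants: 4 2-(benzyloxy)-1-[3,4-bis(benzyloxy)-2-fluorophenyl]ethanol
Product: 5 2-(benzyloxy)-1-[3,4-bis(benzyloxy)-2-fluorophenyl]ethanone
Conditions: Dess–Martin periodinane, CH2Cl2, rt
Reagents that add atoms: none
Why: Dess–Martin oxidation of the benzylic secondary alcohol to the aryl ketone under near-neutral conditions that leave the benzyl ethers and the aryl fluoride untouched.

Step 5
Reactants: 5 2-(benzyloxy)-1-[3,4-bis(benzyloxy)-2-fluorophenyl]ethanone
Product: 6 (Z)-[2-(benzyloxy)-1-[3,4-bis(benzyloxy)-2-fluorophenyl]ethenyl]oxy(trimethyl)silane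
Conditions: LiN(SiMe3)2, Me3SiCl, THF, −78 °C; non-aqueous work-up, used crude
Reagents that add atoms: chlorotrimethylsilane, C[Si](C)(C)Cl
Why: kinetic deprotonation of the alpha-alkoxy ketone gives the lithium-chelated (Z)-enolate, which is trapped on oxygen by Me3SiCl (silyl enol ether formation).

Step 6
Reactants: 6 (Z)-enol silane; 7 3,4-bis(benzyloxy)benzaldehyde
Product: 10 (2R,3R)-3,7,8-tris(benzyloxy)-2-[3,4-bis(benzyloxy)phenyl]chroman-4-one, via silyl aldol adduct 8 (not isolated), via cis-chromanone 9 (not isolated)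
Conditions: O-allyl-N-(9-anthracenylmethyl)cinchonidinium hydrogen difluoride (10 mol %), toluene/CH2Cl2, −50 °C; then CsF (20 mol %), DMF, −50 to 25 °C
Reagents that add atoms: none
Why: Proposed new method: fluoride from the ammonium bifluoride unmasks the (Z)-enolate of 6 as an ion pair with the chiral cation, C3 of this enolate adds to the Si face of aldehyde 7 (C2–C3 bond) and silyl transfer gives aldol adduct 8; on warming, fluoride frees the C2 alkoxide, which attacks C8a of ring A in an intramolecular addition–elimination (SNAr, Meisenheimer charge delocalised into the ortho C4 carbonyl) and expels the fluoride that starts the next cycle, so that Me3SiF is the only stoichiometric by-product. The closest known reaction types are the quaternary ammonium bifluoride-catalysed Mukaiyama aldol of alpha-alkoxy aryl ketone enol silanes with aryl aldehydes and the base- or fluoride-mediated SNAr closure of ortho-fluoroaryl ketones bearing a side-chain oxygen nucleophile to chromanones and chromones; joining them in one flask with fluoride as the chain carrier has not been shown. Ring C closes in a 6-exo sense with respect to the departing fluoride, through a chair-like transition state. C2 (R) is set by the catalyst in the aldol event, and C3 (R) is relayed from it under thermodynamic control, because C3–H is alpha to the C4 ketone and any cis epimer 9 equilibrates in the basic fluoride medium to the diequatorial 2,3-trans chromanone 10. The step needs face selectivity at the aldehyde (catalyst), ring closure through the C2 oxygen only (the C3 oxygen is benzylated and C8a–F is the only activated leaving group), and cyclisation that outruns retro-aldol and beta-elimination (six-membered transition state, only a catalytic concentration of free alkoxide).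

Step 7
Reactants: 10 (2R,3R)-3,7,8-tris(benzyloxy)-2-[3,4-bis(benzyloxy)phenyl]chroman-4-one
Product: 11 (2R,3S,4R)-3,7,8-tris(benzyloxy)-2-[3,4-bis(benzyloxy)phenyl]chroman-4-ol
Conditions: NaBH4, THF/MeOH, 0 °C
Reagents that add atoms: none
Why: borohydride reduction of the aryl ketone; axial hydride delivery to the half-chair with the C2 aryl and C3 benzyloxy groups equatorial should give the equatorial 3,4-trans alcohol, and the C4 configuration is in any case erased in step 9.

Step 8
Reactants: 12 (+)-catechin
Product: 13 (2R,3S)-5,7-bis(benzyloxy)-2-[3,4-bis(benzyloxy)phenyl]chroman-3-ol (5,7,3',4'-tetra-O-benzyl-(+)-catechin)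
Conditions: BnBr, K2CO3, DMF, 0 °C to rt
Reagents that add atoms: benzyl bromide, BrCc1ccccc1
Why: Williamson etherification selective for the four phenols, since K2CO3 does not deprotonate the secondary C3 alcohol; both stereocenters of the lower unit are bought with (+)-catechin.

Step 9
Reactants: 11 (2R,3S,4R)-chroman-4-ol; 13 tetra-O-benzyl-(+)-catechin (3 equiv)
Product: 14 (2R,3S,4S)-3,7,8-tris(benzyloxy)-2-[3,4-bis(benzyloxy)phenyl]-4-[(2R,3S)-5,7-bis(benzyloxy)-2-[3,4-bis(benzyloxy)phenyl]-3-hydroxychroman-8-yl]chromane (nona-O-benzyl oritin-(4α→8)-catechin)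
Conditions: BF3·OEt2 (0.5 equiv), CH2Cl2, −40 to 0 °C
Reagents that add atoms: none
Why: Lewis-acid ionisation of the benzylic C4 alcohol (loss of water) gives a cation stabilised by O1 and the para C7 benzyloxy group, which is captured in a Friedel–Crafts alkylation by C8 of 13 (the more nucleophilic, less hindered position of its phloroglucinol-type ring) anti to the C3 benzyloxy group, setting C4 as S (3,4-trans), while the excess of 13 suppresses further alkylation.

Step 10
Reactants: 14 nona-O-benzyl oritin-(4α→8)-catechin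
Product: 15 oritin-(4α→8)-catechin (target)
Conditions: H2 (1 atm), Pd(OH)2/C, THF/MeOH/H2O, rt
Reagents that add atoms: none
Why: catalytic hydrogenolysis should cleave all nine benzyl ethers (eight aryl, one alkyl) without touching the five stereocenters or the C4–C8 bond, whose diaryl-methine carbon carries no heteroatom leaving group.

**Compound list**

1 | 2-fluoro-3,4-dimethoxybenzaldehyde | COc1ccc(C=O)c(F)c1OC | starting material
2 | 2-fluoro-3,4-dihydroxybenzaldehyde | Oc1ccc(C=O)c(F)c1O | intermediate
3 | 3,4-bis(benzyloxy)-2-fluorobenzaldehyde | O=Cc1ccc(OCc2ccccc2)c(OCc2ccccc2)c1F | intermediate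
4 | 2-(benzyloxy)-1-[3,4-bis(benzyloxy)-2-fluorophenyl]ethanol (racemic) | OC(COCc1ccccc1)c1ccc(OCc2ccccc2)c(OCc2ccccc2)c1F | intermediate
5 | 2-(benzyloxy)-1-[3,4-bis(benzyloxy)-2-fluorophenyl]ethanone | O=C(COCc1ccccc1)c1ccc(OCc2ccccc2)c(OCc2ccccc2)c1F | intermediate
6 | (Z)-[2-(benzyloxy)-1-[3,4-bis(benzyloxy)-2-fluorophenyl]ethenyl]oxy(trimethyl)silane | C[Si](C)(C)O/C(=C\OCc1ccccc1)c1ccc(OCc2ccccc2)c(OCc2ccccc2)c1F | intermediate
7 | 3,4-bis(benzyloxy)benzaldehyde | O=Cc1ccc(OCc2ccccc2)c(OCc2ccccc2)c1 | starting material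
8 | (3R)-2-(benzyloxy)-1-[3,4-bis(benzyloxy)-2-fluorophenyl]-3-[3,4-bis(benzyloxy)phenyl]-3-[(trimethylsilyl)oxy]propan-1-one (C2 epimers) | c1ccc(COc2ccc([C@@H](O[Si](C)(C)C)C(OCc3ccccc3)C(=O)c3ccc(OCc4ccccc4)c(OCc4ccccc4)c3F)cc2OCc2ccccc2)cc1 | intermediate (not isolated)
9 | (2R,3S)-3,7,8-tris(benzyloxy)-2-[3,4-bis(benzyloxy)phenyl]chroman-4-one (2,3-cis) | c1ccc(COc2ccc([C@H]3Oc4c(ccc(OCc5ccccc5)c4OCc4ccccc4)C(=O)[C@H]3OCc3ccccc3)cc2OCc2ccccc2)cc1 | intermediate (not isolated)
10 | (2R,3R)-3,7,8-tris(benzyloxy)-2-[3,4-bis(benzyloxy)phenyl]chroman-4-one (2,3-trans) | c1ccc(COc2ccc([C@H]3Oc4c(ccc(OCc5ccccc5)c4OCc4ccccc4)C(=O)[C@@H]3OCc3ccccc3)cc2OCc2ccccc2)cc1 | intermediate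
11 | (2R,3S,4R)-3,7,8-tris(benzyloxy)-2-[3,4-bis(benzyloxy)phenyl]chroman-4-ol | c1ccc(COc2ccc([C@H]3Oc4c(ccc(OCc5ccccc5)c4OCc4ccccc4)[C@@H](O)[C@@H]3OCc3ccccc3)cc2OCc2ccccc2)cc1 | intermediate
12 | (+)-catechin, (2R,3S) | Oc1cc(O)c2c(c1)O[C@H](c1ccc(O)c(O)c1)[C@@H](O)C2 | starting material
13 | (2R,3S)-5,7-bis(benzyloxy)-2-[3,4-bis(benzyloxy)phenyl]chroman-3-ol | c1ccc(COc2cc(OCc3ccccc3)c3c(c2)O[C@H](c2ccc(OCc4ccccc4)c(OCc4ccccc4)c2)[C@@H](O)C3)cc1 | intermediate
14 | nona-O-benzyl oritin-(4α→8)-catechin, upper (2R,3S,4S), lower (2R,3S) | c1ccc(COc2ccc([C@H]3Oc4c(ccc(OCc5ccccc5)c4OCc4ccccc4)[C@@H](c4c(OCc5ccccc5)cc(OCc5ccccc5)c5c4O[C@H](c4ccc(OCc6ccccc6)c(OCc6ccccc6)c4)[C@@H](O)C5)[C@@H]3OCc3ccccc3)cc2OCc2ccccc2)cc1 | intermediate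
15 | oritin-(4α→8)-catechin (CNP0231186.1) | Oc1ccc([C@H]2Oc3c(ccc(O)c3O)[C@@H](c3c(O)cc(O)c4c3O[C@H](c3ccc(O)c(O)c3)[C@@H](O)C4)[C@@H]2O)cc1O | target

**Step count**

Total step count: 10. Longest linear sequence: 9 steps (steps 1–7, 9, 10).

**Steps most likely to fail**

Step 6 (proposed new method). The aldolate may revert (retro-aldol) or lose water by beta-elimination before ring closure, and ring C may open by elimination of the ring A phenoxide during the C3 equilibration. Each process erodes the C2 configuration or the yield, and a slow SNAr on the electron-rich ring A would let them win.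

The fallback uses known chemistry only. It sets out from aldehyde 7, with commercial 2,3,4-trihydroxyacetophenone as the ring A source, and returns at 10. Benzylation of the two non-chelated phenols of the acetophenone (BnBr, K2CO3, acetone) should give 1-[3,4-bis(benzyloxy)-2-hydroxyphenyl]ethanone F1, and protection of the remaining chelated phenol with MOMCl and i-Pr2NEt should give 1-[3,4-bis(benzyloxy)-2-(methoxymethoxy)phenyl]ethanone F2. Claisen–Schmidt condensation of F2 with 7 (KOH, EtOH) should give (E)-1-[3,4-bis(benzyloxy)-2-(methoxymethoxy)phenyl]-3-[3,4-bis(benzyloxy)phenyl]prop-2-en-1-one F3. Julia–Colonna epoxidation (poly-L-leucine, urea–H2O2, DBU, THF) should then give [(2R,3S)-3-[3,4-bis(benzyloxy)phenyl]oxiran-2-yl][3,4-bis(benzyloxy)-2-(methoxymethoxy)phenyl]methanone F4. Methanolic HCl removes the MOM group to give [(2R,3S)-3-[3,4-bis(benzyloxy)phenyl]oxiran-2-yl][3,4-bis(benzyloxy)-2-hydroxyphenyl]methanone F5, which is not isolated; its phenol opens the oxirane at the benzylic carbon with inversion to give (2R,3R)-7,8-bis(benzyloxy)-2-[3,4-bis(benzyloxy)phenyl]-3-hydroxychroman-4-one F6. O-Benzylation of F6 under acid (benzyl 2,2,2-trichloroacetimidate, cat. TfOH, CH2Cl2), which avoids base-induced epimerisation, should give 10.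

Step 9. Ionisation of the 5-deoxy benzylic alcohol may be slow relative to acid-promoted side reactions. Capture may also occur through C6 of the nucleophile, syn to the C3 benzyloxy group, or a second time on the product.

Any C6-linked or 4-epimeric dimer would be removed by chromatography at the stage of 14.

Step 10. Ninefold debenzylation may stall at partly benzylated stages (the alkyl benzyl ether at C3 is the slowest), and the free pyrogallol-type ring A may oxidise in air during prolonged reaction and isolation.

The fallback sets out from 14 and returns at 15. Lewis-acid debenzylation with BCl3 and pentamethylbenzene as benzyl-cation scavenger (CH2Cl2, −78 °C, then MeOH quench) replaces the heterogeneous hydrogenolysis and makes no new intermediate.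

**Further compounds**

F1 | step 6 | 1-[3,4-bis(benzyloxy)-2-hydroxyphenyl]ethanone | CC(=O)c1ccc(OCc2ccccc2)c(OCc2ccccc2)c1O
F2 | step 6 | 1-[3,4-bis(benzyloxy)-2-(methoxymethoxy)phenyl]ethanone | CC(=O)c1ccc(OCc2ccccc2)c(OCc2ccccc2)c1OCOC
F3 | step 6 | (E)-1-[3,4-bis(benzyloxy)-2-(methoxymethoxy)phenyl]-3-[3,4-bis(benzyloxy)phenyl]prop-2-en-1-one | O=C(/C=C/c1ccc(OCc2ccccc2)c(OCc2ccccc2)c1)c1ccc(OCc2ccccc2)c(OCc2ccccc2)c1OCOC
F4 | step 6 | [(2R,3S)-3-[3,4-bis(benzyloxy)phenyl]oxiran-2-yl][3,4-bis(benzyloxy)-2-(methoxymethoxy)phenyl]methanone | O=C([C@@H]1O[C@H]1c1ccc(OCc2ccccc2)c(OCc2ccccc2)c1)c1ccc(OCc2ccccc2)c(OCc2ccccc2)c1OCOC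
F5 | step 6 | [(2R,3S)-3-[3,4-bis(benzyloxy)phenyl]oxiran-2-yl][3,4-bis(benzyloxy)-2-hydroxyphenyl]methanone | O=C([C@@H]1O[C@H]1c1ccc(OCc2ccccc2)c(OCc2ccccc2)c1)c1ccc(OCc2ccccc2)c(OCc2ccccc2)c1O
F6 | step 6 | (2R,3R)-7,8-bis(benzyloxy)-2-[3,4-bis(benzyloxy)phenyl]-3-hydroxychroman-4-one | c1ccc(COc2ccc([C@H]3Oc4c(ccc(OCc5ccccc5)c4OCc4ccccc4)C(=O)[C@@H]3O)cc2OCc2ccccc2)cc1
F0 | step 10 | none | none
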